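If we run this flask again, the figure to follow is how much of the initiator charge becomes living ends, and for how long those ends then work on the free monomer.

free monomer 0.93 M (fed, over 2.5 min); initiator 4.7 mM; time 2.5 h; the fed solution adds 0.50 times the starting volume

    free monomer + initiator → living end + monomer in chains (k1 = 1.8 M⁻¹ min⁻¹)
    free monomer + living end → monomer in chains + living end, rate k2*[living end]*[free monomer] (k2 = 5.8 M⁻¹ min⁻¹)
    2 initiator → spent initiator (k3 = 3.4 M⁻¹ min⁻¹)

* average number of monomer units in a chain (chains begun, living or dead) at 2.5 h
* part of the free monomer that has reacted at 2.5 h

- for a step with 2 of a species take k times the square, and two of it per event
- every charge counts on the volume at the start, and the solution that is fed holds the whole dose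
- the average divides the monomer in chains by the number of chains begun, living and dead together
- run time (flask): 2.5 h

1. The feed raises the free monomer steadily, so the initiator's rate per minute climbs with time. That rate times the elapsed time reaches one at 1.22 min, far shorter than the 2.5 h run, so we let the living ends stand from the end of the feed.

2. As a first pass, every initiator begins a chain. In the full volume that gives 3.13 mM of living ends.

3. With the ends steady, the free monomer falls at first order (pseudo-first-order). The fraction left is one over e raised to the growth constant times the living ends times the time after the feed. That power is 2.68, so 6.86% is left and the average chain has 184 units.

4. The weak link is "every initiator". At its full charge the pairing to spent initiator takes 0.0320 min⁻¹ of the initiator. Over 1.22 min, with the volume then at 1.24 starting volumes, that comes to a fraction 3.14%.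

5. The living ends become 3.03 mM. Now 2.60 is our monomer exponent, the growth constant times the living ends times the time after the feed. It gives 92.5% of the free monomer reacted and an average of 189 units.

The forecast says 189 (186 to 193) units and 92.6% (92.2% to 93%) reacted, on the ground that “initiation outruns propagation”.

The flask gives 189 and 92.6%.

 The neighbour flask holds 0.0019 M of initiator, all else as before. In our rule the lost fraction goes with the charge, so it becomes 1.27%. The living ends become 1.25 mM, and the exponent falls from 2.60 to 1.07, which leaves 34.3% of the free monomer and an average of 326 units. That neighbour flask shows 34% of the free monomer left, 65.9% reacted, and an average of 327 units.

The constants were drawn at random within sensible limits; the rest is arithmetic.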